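**Retrosynthetic overview**
1. The target is a eudesm-4-ene carrying a 3β-enoate, an 8β-acetate and a C7 methyl acrylate. The last operations are Steglich acylation at O-3, acetylation at O-8, and opening of a cis-fused 8β,12-lactone (exocyclic methylene installed by Mannich reaction and elimination) to the methyl ester.
2. The lactone comes from a C8 ketone by C7 alkylation with a bromoacetate and α-face hydride delivery. The C3 oxygen comes from bis-allylic oxidation of a ring A cyclohexa-1,4-diene, hydrogenation of C1=C2 and Luche reduction.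
3. Key disconnection: the tetrasubstituted C4=C5 alkene shared by rings A and B (C15 methyl on C4), next to quaternary C10, is the former alkyne C15–C4≡C5–C6 of an acyclic (E)-dienyne that adds to the diene C10=C1–C2=C3. Zerovalent nickel forms C5–C10 (ring B closes first) and then C3–C4 (ring A) in one step.
4. The dienyne is built from (R)-epichlorohydrin by two epoxide openings (silylpropargyllithium, then acetylide), methylalumination–iodination, vinyl coupling and alkyne methylation. Its C8 silyloxy centre relays chirality to C10 and is later erased.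

Key step: step 8

Remark: eudesmane numbering is used throughout (ring A = C1–C5 and C10; ring B = C5–C10; C14 on C10, C15 on C4, C11–C13 on C7; β is the face of the C10 methyl).
Assumption: (E)-3-methylpent-2-enoic acid (38) is bought as the geometrically pure acid.

**Route**

Step 1
Reactants: 1 (R)-epichlorohydrin; 2 1-(triisopropylsilyl)prop-1-yne
Product: 4 (R)-1-chloro-6-(triisopropylsilyl)hex-5-yn-2-ol, via silylpropargyllithium 3 (not isolated)
Conditions: 2, n-BuLi, THF, −20 °C; then BF3·OEt2, 1, −78 °C; H2O work-up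
Reagents that add atoms: none
Why: BF3-assisted SN2 opening of the terminal epoxide at its CH2 carbon by the silyl-substituted propargyllithium (Yamaguchi-type epoxide alkylation), in which the bulky silyl group enforces attack through the propargylic carbon and the stereocentre, whose C–O bond is not touched, keeps its configuration.

Step 2
Reactants: 4 (R)-1-chloro-6-(triisopropylsilyl)hex-5-yn-2-ol; 5 lithium acetylide–ethylenediamine complex (LiC≡CH·H2NCH2CH2NH2)
Product: 7 (R)-8-(triisopropylsilyl)octa-1,7-diyn-4-ol, via terminal epoxide 6 (not isolated)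
Conditions: 5 (3 equiv), DMSO, 0 °C → rt; H2O work-up
Reagents that add atoms: none
Why: The lithium alkoxide closes to the terminal epoxide by intramolecular Williamson displacement of chloride and a second acetylide opens it at the CH2 carbon (SN2 epoxide alkynylation), so no bond to the carbinol centre is broken and the silyl-capped alkyne stays inert.

Step 3
Reactants: 7 (R)-8-(triisopropylsilyl)octa-1,7-diyn-4-ol
Product: 9 (1E,4R)-1-iodo-2-methyl-8-(triisopropylsilyl)oct-1-en-7-yn-4-ol, via alkenylalane 8 (not isolated)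
Conditions: AlMe3 (3.5 equiv), Cp2ZrCl2 (0.25 equiv), CH2Cl2, 0 °C → rt; then I2, THF, −30 → 0 °C
Reagents that add atoms: trimethylaluminium C[Al](C)C; iodine II
Why: Negishi zirconium-catalysed methylalumination adds CH3 and Al syn across the terminal alkyne with CH3 on the internal carbon (the hindered silyl alkyne does not react and the hydroxyl travels as its aluminium alkoxide), and iodinolysis of the C–Al bond with retention should give the (E)-iodoalkene.

Step 4
Reactants: 9 (1E,4R)-1-iodo-2-methyl-8-(triisopropylsilyl)oct-1-en-7-yn-4-ol; 10 tributyl(vinyl)stannane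
Product: 11 (5R,7E)-7-methyl-1-(triisopropylsilyl)deca-7,9-dien-1-yn-5-ol
Conditions: 10 (1.2 equiv), PdCl2(MeCN)2 (5 mol%), DMF, rt
Reagents that add atoms: none
Why: Stille cross-coupling of the alkenyl iodide with the vinylstannane proceeds with retention of alkene geometry and tolerates the free hydroxyl and the silyl alkyne, giving the (E)-1,3-diene.

Step 5
Reactants: 11 (5R,7E)-7-methyl-1-(triisopropylsilyl)deca-7,9-dien-1-yn-5-ol
Product: 12 (5R,7E)-7-methyldeca-7,9-dien-1-yn-5-ol
Conditions: Bu4NF, THF, 0 °C → rt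
Reagents that add atoms: none
Why: Fluoride-induced protodesilylation of the alkynylsilane frees the terminal alkyne without touching the diene or the stereocentre.

Step 6
Reactants: 12 (5R,7E)-7-methyldeca-7,9-dien-1-yn-5-ol
Product: 13 tert-butyldimethyl{[(5R,7E)-7-methyldeca-7,9-dien-1-yn-5-yl]oxy}silane
Conditions: TBSCl, imidazole, DMF, rt
Reagents that add atoms: tert-butyldimethylsilyl chloride CC(C)(C)[Si](C)(C)Cl
Why: Imidazole-mediated silylation of the secondary alcohol installs the bulky ether that is to sit equatorial in the cyclisation.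

Step 7
Reactants: 13 tert-butyldimethyl{[(5R,7E)-7-methyldeca-7,9-dien-1-yn-5-yl]oxy}silane
Product: 15 tert-butyldimethyl{[(3E,6R)-4-methylundeca-1,3-dien-9-yn-6-yl]oxy}silane, via lithium acetylide 14 (not isolated)
Conditions: n-BuLi (1.05 equiv), THF, −78 °C; MeI, −78 °C → rt
Reagents that add atoms: iodomethane CI
Why: Deprotonation of the terminal alkyne, by far the most acidic C–H, and SN2 methylation of the lithium acetylide give the methyl alkyne that carries C15.

Step 8
Reactants: 15 tert-butyldimethyl{[(3E,6R)-4-methylundeca-1,3-dien-9-yn-6-yl]oxy}silane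
Product: 16 cycloadduct 8α-(tert-butyldimethylsilyloxy)-11,12,13-trinoreudesma-1,4-diene [tert-butyl{[(2R,8aS)-5,8a-dimethyl-1,2,3,4,6,8a-hexahydronaphthalen-2-yl]oxy}dimethylsilane]
Conditions: Ni(cod)2 (10–20 mol%), P(O-2-biphenylyl)3 (30–60 mol%), degassed THF (0.01 M), 25 → 60 °C
Reagents that add atoms: none
Why: Zerovalent nickel carrying one bulky phosphite binds the alkyne and the near C10=C1 alkene and couples them oxidatively to a nickelacyclopentene (new C5–C10 bond, nickel on C4 and C1); the allyl unit C1–C2–C3 then slips so that nickel sits on C3 in a seven-membered metallacycle, and reductive elimination forms C3–C4 and returns zerovalent nickel. The closest known reaction type is the Ni(cod)2/triaryl phosphite-catalysed intramolecular [4+2] cycloaddition of unactivated dienynes to bicyclic cyclohexa-1,4-dienes; a fully substituted diene terminus and a four-atom tether put this substrate at the demanding end of that class. Ring B (C5–C6–C7–C8–C9–C10) closes in the oxidative coupling as a six-membered ring, exo to both π bonds (C4 and C1 stay outside it), and ring A (C10–C1–C2–C3–C4–C5) closes in the reductive elimination as the six-membered 1,4-diene of a formal [4+2]. The only new stereocentre, C10, is controlled by C8: in the chair-like tether the C10 methyl becomes axial on ring B, so the silyloxy group stays equatorial and ends trans to it (8α-OTBS, 10β-CH3; 8R,10S), the other chair being penalised by a 1,3-diaxial CH3/OSi contact. The step needs cross-coupling of alkyne and diene to win over alkyne oligomerisation (high dilution, an internal alkyne and the bulky phosphite serve this) and needs the (E)-geometry of C10=C1 from steps 3 and 4, which keeps the tether on the outside of the diene; the quaternary C10 also rules out aromatisation of the product.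

Step 9
Reactants: 16 cycloadduct 8α-(tert-butyldimethylsilyloxy)-11,12,13-trinoreudesma-1,4-diene
Product: 17 11,12,13-trinoreudesma-1,4-dien-8α-ol [(2R,8aS)-5,8a-dimethyl-1,2,3,4,6,8a-hexahydronaphthalen-2-ol]
Conditions: Bu4NF, THF, rt
Reagents that add atoms: none
Why: Fluoride cleavage of the secondary silyl ether; the skipped diene is inert.

Step 10
Reactants: 17 11,12,13-trinoreudesma-1,4-dien-8α-ol
Product: 18 (10S)-11,12,13-trinoreudesma-1,4-dien-8-one [(S)-5,8a-dimethyl-3,4,6,8a-tetrahydronaphthalen-2(1H)-one]
Conditions: Dess–Martin periodinane, CH2Cl2, rt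
Reagents that add atoms: none
Why: Dess–Martin oxidation of the secondary alcohol under near-neutral conditions erases the relay stereocentre without isomerising the 1,4-diene.

Step 11
Reactants: 18 (10S)-11,12,13-trinoreudesma-1,4-dien-8-one; 19 methyl bromoacetate
Product: 21 methyl 8-oxo-13-noreudesma-1,4-dien-12-oate (both C7 epimers), via lithium enolate 20 (not isolated)
Conditions: LiN(i-Pr)2 (1.05 equiv), THF, −78 °C; 19, DMPU, −78 → −30 °C
Reagents that add atoms: none
Why: Kinetic deprotonation takes place at C7, away from the neopentyl C9 next to quaternary C10, and the lithium enolate is C-alkylated by the bromoacetate (SN2 enolate alkylation), the C7 configuration being settled in the next step.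

Step 12
Reactants: 21 methyl 8-oxo-13-noreudesma-1,4-dien-12-oate (both C7 epimers)
Product: 22 methyl (7R,10S)-8-oxo-13-noreudesma-1,4-dien-12-oate (7β side chain, 7αH)
Conditions: NaOMe (0.2 equiv), MeOH, 0 °C → rt
Reagents that add atoms: none
Why: Base-mediated epimerisation through the C7 enolate should funnel both epimers to the equatorial 7β side chain on the conformationally locked ring B (C10 methyl axial).

Step 13
Reactants: 22 methyl (7R,10S)-8-oxo-13-noreudesma-1,4-dien-12-oate
Product: 24 cis-fused lactone 13-noreudesma-1,4-dien-8β,12-olide (7R,8R,10S), via lithium alkoxide 23 (not isolated)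
Conditions: LiBH(s-Bu)3 (1.1 equiv), THF, −78 → 0 °C; aqueous work-up
Reagents that add atoms: none
Why: The bulky trialkylborohydride attacks the C8 carbonyl from the equatorial α-face, the β-face being screened by the axial C10 methyl, to give the axial 8β-alkoxide, which is cis to the 7β-acetate arm and closes to the cis-fused γ-lactone by intramolecular transesterification.

Step 14
Reactants: 24 cis-fused lactone 13-noreudesma-1,4-dien-8β,12-olide
Product: 25 dienone 3-oxo-13-noreudesma-1,4-dien-8β,12-olide
Conditions: (C5H5NH)2Cr2O7 (PDC), t-BuOOH, Celite, benzene, rt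
Reagents that add atoms: tert-butyl hydroperoxide CC(C)(C)OO
Why: Allylic oxidation by the hexavalent chromium/t-BuOOH couple (chromium as mediator, hydroperoxide as oxidant) removes the weak bis-allylic C3–H and should deliver the cross-conjugated 2,5-cyclohexadienone, as known for cyclohexa-1,4-dienes whose second sp3 carbon is quaternary.

Step 15
Reactants: 25 dienone 3-oxo-13-noreudesma-1,4-dien-8β,12-olide
Product: 26 enone 3-oxo-13-noreudesm-4-en-8β,12-olide (7R,8R,10R)
Conditions: H2 (1 atm), RhCl(PPh3)3 (10 mol%), benzene, rt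
Reagents that add atoms: none
Why: Homogeneous hydrogenation with RhCl(PPh3)3 reduces the disubstituted C1=C2 bond of the cross-conjugated dienone and leaves the tetrasubstituted C4=C5 bond, as in the known conversion of steroidal 1,4-dien-3-ones into 4-en-3-ones.

Step 16
Reactants: 26 enone 3-oxo-13-noreudesm-4-en-8β,12-olide
Product: 27 allylic alcohol 3β-hydroxy-13-noreudesm-4-en-8β,12-olide (3S,7R,8R,10R)
Conditions: NaBH4, CeCl3·7H2O, MeOH, −78 → −40 °C
Reagents that add atoms: none
Why: Luche 1,2-reduction, in which hydride adds axially to C3 from the α-face, anti to the angular C10 methyl, should give the pseudo-equatorial 3β-alcohol without reducing the lactone.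

Step 17
Reactants: 27 allylic alcohol 3β-hydroxy-13-noreudesm-4-en-8β,12-olide
Product: 28 silyl ether 3β-(tert-butyldimethylsilyloxy)-13-noreudesm-4-en-8β,12-olide
Conditions: TBSCl, imidazole, DMF, rt
Reagents that add atoms: tert-butyldimethylsilyl chloride CC(C)(C)[Si](C)(C)Cl
Why: Imidazole-mediated silylation protects O-3 for the enolate and hydroxide steps that follow.

Step 18
Reactants: 28 silyl ether 3β-(tert-butyldimethylsilyloxy)-13-noreudesm-4-en-8β,12-olide; 29 Eschenmoser's salt (dimethylmethyleneammonium iodide)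
Product: 31 Mannich base 13-(dimethylamino)-3β-(tert-butyldimethylsilyloxy)eudesm-4-en-8β,12-olide (C11 epimers), via lactone enolate 30 (not isolated)
Conditions: LiN(i-Pr)2 (1.2 equiv), THF, −78 °C; 29, −78 °C → rt
Reagents that add atoms: none
Why: The lactone enolate adds to the iminium salt at C11 (Mannich reaction), and the C11 configuration is irrelevant because that centre becomes sp2 in the next step.

Step 19
Reactants: 31 Mannich base 13-(dimethylamino)-3β-(tert-butyldimethylsilyloxy)eudesm-4-en-8β,12-olide
Product: 33 α-methylene lactone 3β-(tert-butyldimethylsilyloxy)eudesma-4,11(13)-dien-8β,12-olide, via ammonium iodide 32 (not isolated)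
Conditions: MeI, THF, rt; then aq. NaHCO3, CH2Cl2, rt
Reagents that add atoms: none
Why: N-methylation turns the amine into a trimethylammonium leaving group and mild base effects β-elimination (E1cB, Hofmann-type) to the exocyclic C11=C13 alkene.

Step 20
Reactants: 33 α-methylene lactone 3β-(tert-butyldimethylsilyloxy)eudesma-4,11(13)-dien-8β,12-olide
Product: 35 methyl 8β-hydroxy-3β-(tert-butyldimethylsilyloxy)eudesma-4,11(13)-dien-12-oate, via potassium carboxylate 34 (not isolated)
Conditions: KOH (1.05 equiv), THF–H2O, 0 °C → rt; concentrate; MeI, DMF, 0 °C → rt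
Reagents that add atoms: potassium hydroxide [K+].[OH-]; iodomethane CI
Why: Saponification opens the lactone at the acyl C–O bond, so C8 keeps its configuration, and the potassium carboxylate is O-alkylated by iodomethane (SN2) under conditions that leave the hindered axial 8β-hydroxyl untouched.

Step 21
Reactants: 35 methyl 8β-hydroxy-3β-(tert-butyldimethylsilyloxy)eudesma-4,11(13)-dien-12-oate
Product: 36 methyl 8β-acetoxy-3β-(tert-butyldimethylsilyloxy)eudesma-4,11(13)-dien-12-oate
Conditions: Ac2O, DMAP (cat.), pyridine, rt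
Reagents that add atoms: acetic anhydride CC(=O)OC(C)=O
Why: DMAP-catalysed acetylation of the axial 8β-alcohol should outrun re-closure of the lactone.

Step 22
Reactants: 36 methyl 8β-acetoxy-3β-(tert-butyldimethylsilyloxy)eudesma-4,11(13)-dien-12-oate
Product: 37 methyl 8β-acetoxy-3β-hydroxyeudesma-4,11(13)-dien-12-oate
Conditions: HF·pyridine, pyridine, THF, 0 °C → rt
Reagents that add atoms: none
Why: Buffered HF·pyridine cleaves the allylic silyl ether (fluoride desilylation) without touching the acetate, the methyl ester or the acrylate.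

Step 23
Reactants: 37 methyl 8β-acetoxy-3β-hydroxyeudesma-4,11(13)-dien-12-oate; 38 (E)-3-methylpent-2-enoic acid
Product: 39 methyl (3S,7R,8R,10R)-8β-acetoxy-3β-[(E)-3-methylpent-2-enoyloxy]eudesma-4,11(13)-dien-12-oate (target CNP0118541.1)
Conditions: 38 (1.5 equiv), DCC, DMAP (0.1 equiv), CH2Cl2, 0 °C → rt
Reagents that add atoms: none
Why: Steglich esterification acylates the 3β-alcohol with retention at C3, and low temperature with little DMAP keeps the (E)-enoate from deconjugating or isomerising.

**Compound list**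
1 | (R)-epichlorohydrin | ClC[C@H]1CO1 | starting material
2 | 1-(triisopropylsilyl)prop-1-yne | CC#C[Si](C(C)C)(C(C)C)C(C)C | starting material
3 | [3-(triisopropylsilyl)prop-2-yn-1-yl]lithium | [Li]CC#C[Si](C(C)C)(C(C)C)C(C)C | intermediate
4 | (R)-1-chloro-6-(triisopropylsilyl)hex-5-yn-2-ol | CC(C)[Si](C(C)C)(C(C)C)C#CCC[C@@H](O)CCl | intermediate
5 | lithium acetylide–ethylenediamine complex | [Li]C#C.NCCN | starting material
6 | triisopropyl{4-[(2R)-oxiran-2-yl]but-1-yn-1-yl}silane | CC(C)[Si](C(C)C)(C(C)C)C#CCC[C@@H]1CO1 | intermediate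
7 | (R)-8-(triisopropylsilyl)octa-1,7-diyn-4-ol | CC(C)[Si](C(C)C)(C(C)C)C#CCC[C@@H](O)CC#C | intermediate
8 | (1E,4R)-alkenyl(dimethyl)alane of 7, O-4 as dimethylaluminium alkoxide | CC(C)[Si](C(C)C)(C(C)C)C#CCC[C@@H](O[Al](C)C)C/C(C)=C/[Al](C)C | intermediate
9 | (1E,4R)-1-iodo-2-methyl-8-(triisopropylsilyl)oct-1-en-7-yn-4-ol | CC(C)[Si](C(C)C)(C(C)C)C#CCC[C@@H](O)C/C(C)=C/I | intermediate
10 | tributyl(vinyl)stannane | C=C[Sn](CCCC)(CCCC)CCCC | starting material
11 | (5R,7E)-7-methyl-1-(triisopropylsilyl)deca-7,9-dien-1-yn-5-ol | CC(C)[Si](C(C)C)(C(C)C)C#CCC[C@@H](O)C/C(C)=C/C=C | intermediate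
12 | (5R,7E)-7-methyldeca-7,9-dien-1-yn-5-ol | C#CCC[C@@H](O)C/C(C)=C/C=C | intermediate
13 | tert-butyldimethyl{[(5R,7E)-7-methyldeca-7,9-dien-1-yn-5-yl]oxy}silane | C#CCC[C@@H](O[Si](C)(C)C(C)(C)C)C/C(C)=C/C=C | intermediate
14 | lithium acetylide of 13 | [Li]C#CCC[C@@H](O[Si](C)(C)C(C)(C)C)C/C(C)=C/C=C | intermediate
15 | tert-butyldimethyl{[(3E,6R)-4-methylundeca-1,3-dien-9-yn-6-yl]oxy}silane (key-step precursor) | CC#CCC[C@@H](O[Si](C)(C)C(C)(C)C)C/C(C)=C/C=C | intermediate
16 | 8α-(tert-butyldimethylsilyloxy)-11,12,13-trinoreudesma-1,4-diene (8R,10S) | CC1=C2CC[C@@H](O[Si](C)(C)C(C)(C)C)C[C@@]2(C)C=CC1 | intermediate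
17 | 11,12,13-trinoreudesma-1,4-dien-8α-ol | CC1=C2CC[C@@H](O)C[C@@]2(C)C=CC1 | intermediate
18 | (10S)-11,12,13-trinoreudesma-1,4-dien-8-one | CC1=C2CCC(=O)C[C@@]2(C)C=CC1 | intermediate
19 | methyl bromoacetate | COC(=O)CBr | starting material
20 | lithium Δ7-enolate of 18 | CC1=C2CC=C(O[Li])C[C@@]2(C)C=CC1 | intermediate
21 | methyl 8-oxo-13-noreudesma-1,4-dien-12-oate (C7 epimers) | COC(=O)CC1CC2=C(C)CC=C[C@]2(C)CC1=O | intermediate
22 | methyl (7R,10S)-8-oxo-13-noreudesma-1,4-dien-12-oate | COC(=O)C[C@H]1CC2=C(C)CC=C[C@]2(C)CC1=O | intermediate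
23 | lithium 8β-alkoxide of the reduced keto ester | COC(=O)C[C@H]1CC2=C(C)CC=C[C@]2(C)C[C@H]1O[Li] | intermediate
24 | 13-noreudesma-1,4-dien-8β,12-olide (cis-fused) | O=C1C[C@H]2CC3=C(C)CC=C[C@]3(C)C[C@H]2O1 | intermediate
25 | 3-oxo-13-noreudesma-1,4-dien-8β,12-olide | O=C1C[C@H]2CC3=C(C)C(=O)C=C[C@]3(C)C[C@H]2O1 | intermediate
26 | 3-oxo-13-noreudesm-4-en-8β,12-olide | O=C1C[C@H]2CC3=C(C)C(=O)CC[C@]3(C)C[C@H]2O1 | intermediate
27 | 3β-hydroxy-13-noreudesm-4-en-8β,12-olide | O=C1C[C@H]2CC3=C(C)[C@@H](O)CC[C@]3(C)C[C@H]2O1 | intermediate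
28 | 3β-(tert-butyldimethylsilyloxy)-13-noreudesm-4-en-8β,12-olide | O=C1C[C@H]2CC3=C(C)[C@@H](O[Si](C)(C)C(C)(C)C)CC[C@]3(C)C[C@H]2O1 | intermediate
29 | Eschenmoser's salt (dimethylmethyleneammonium iodide) | C=[N+](C)C.[I-] | starting material
30 | lithium enolate of lactone 28 | [Li]OC1=C[C@H]2CC3=C(C)[C@@H](O[Si](C)(C)C(C)(C)C)CC[C@]3(C)C[C@H]2O1 | intermediate
31 | 13-(dimethylamino)-3β-(tert-butyldimethylsilyloxy)eudesm-4-en-8β,12-olide (C11 epimers) | CN(C)CC1[C@H]2CC3=C(C)[C@@H](O[Si](C)(C)C(C)(C)C)CC[C@]3(C)C[C@H]2OC1=O | intermediate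
32 | trimethylammonium iodide of 31 | C[N+](C)(C)CC1[C@H]2CC3=C(C)[C@@H](O[Si](C)(C)C(C)(C)C)CC[C@]3(C)C[C@H]2OC1=O.[I-] | intermediate
33 | 3β-(tert-butyldimethylsilyloxy)eudesma-4,11(13)-dien-8β,12-olide | C=C1[C@H]2CC3=C(C)[C@@H](O[Si](C)(C)C(C)(C)C)CC[C@]3(C)C[C@H]2OC1=O | intermediate
34 | potassium 8β-hydroxy-3β-(tert-butyldimethylsilyloxy)eudesma-4,11(13)-dien-12-oate | C=C(C(=O)[O-])[C@H]1CC2=C(C)[C@@H](O[Si](C)(C)C(C)(C)C)CC[C@]2(C)C[C@H]1O.[K+] | intermediate
35 | methyl 8β-hydroxy-3β-(tert-butyldimethylsilyloxy)eudesma-4,11(13)-dien-12-oate | C=C(C(=O)OC)[C@H]1CC2=C(C)[C@@H](O[Si](C)(C)C(C)(C)C)CC[C@]2(C)C[C@H]1O | intermediate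
36 | methyl 8β-acetoxy-3β-(tert-butyldimethylsilyloxy)eudesma-4,11(13)-dien-12-oate | C=C(C(=O)OC)[C@H]1CC2=C(C)[C@@H](O[Si](C)(C)C(C)(C)C)CC[C@]2(C)C[C@H]1OC(C)=O | intermediate
37 | methyl 8β-acetoxy-3β-hydroxyeudesma-4,11(13)-dien-12-oate | C=C(C(=O)OC)[C@H]1CC2=C(C)[C@@H](O)CC[C@]2(C)C[C@H]1OC(C)=O | intermediate
38 | (E)-3-methylpent-2-enoic acid | CC/C(C)=C/C(=O)O | starting material
39 | methyl (3S,7R,8R,10R)-8β-acetoxy-3β-[(E)-3-methylpent-2-enoyloxy]eudesma-4,11(13)-dien-12-oate | C=C(C(=O)OC)[C@H]1CC2=C(C)[C@@H](OC(=O)/C=C(\C)CC)CC[C@]2(C)C[C@H]1OC(C)=O | target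

**Step count**
Total: 23 steps. Longest linear sequence: 23 steps, from (R)-epichlorohydrin 1 to 39.

**Three steps most likely to fail**

1. Step 8 (key step). What may go wrong: oxidative coupling at the fully substituted diene terminus may be slower than alkyne oligomerisation, and the equatorial preference of the silyloxy group may not translate into full facial selectivity at C10. Fallback, setting out from 13 and returning at 16: the cycloaddition is run thermally on an activated alkyne. Compound 13 is deprotonated with n-BuLi and acylated with methyl chloroformate to the alkynoate methyl (6R,8E)-6-(tert-butyldimethylsilyloxy)-8-methylundeca-8,10-dien-2-ynoate F1. Intramolecular Diels–Alder reaction of F1 (toluene, BHT, 160–180 °C, sealed tube) should give the diene ester methyl 8α-(tert-butyldimethylsilyloxy)-11,12,13-trinoreudesma-1,4-dien-15-oate F2, with the same chair control of C10. Reduction with i-Bu2AlH (CH2Cl2, −78 °C) gives the allylic alcohol 8α-(tert-butyldimethylsilyloxy)-11,12,13-trinoreudesma-1,4-dien-15-ol F3. Its sulfate monoester (SO3·pyridine, THF) is displaced by hydride (LiAlH4), which turns C15 into the methyl group of 16.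

2. Step 14. What may go wrong: loss of site selectivity in the oxidation, by oxygen capture at C1 or C5 of the pentadienyl intermediate or by attack at the allylic C6 or C15 positions, and over-oxidation. Fallback, setting out from 24 and returning at 25: oxygen is introduced by a pericyclic route. SeO2 (cat.) with t-BuOOH in CH2Cl2 hydroxylates by an ene reaction followed by a [2,3]-sigmatropic shift, which returns oxygen to the carbon that lost hydrogen. C3 is the only position allylic to both alkenes, so this should give the bis-allylic alcohol 3-hydroxy-13-noreudesma-1,4-dien-8β,12-olide F4 (C3 epimers). MnO2 in CH2Cl2 then oxidises F4 to dienone 25.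

3. Step 20. What may go wrong: conjugate addition of hydroxide to the exocyclic methylene, and re-closure of the lactone from the hydroxy ester before it is acetylated. Fallback, setting out from 31 and returning at 36: the lactone is opened while the methylene is still masked as the amine. Mannich base 31 is saponified (KOH, THF–H2O) to potassium 13-(dimethylamino)-8β-hydroxy-3β-(tert-butyldimethylsilyloxy)eudesm-4-en-12-oate F5. Excess MeI in DMF esterifies the carboxylate and quaternises the amine, giving the hydroxy ester trimethylammonium iodide F6. Ac2O, DMAP and Et3N in CH2Cl2 acetylate O-8 to the acetoxy ester trimethylammonium iodide F7, which loses trimethylamine in the same flask to give 36, by-passing 33 and 35.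

**Further compounds**
F1 | step 8 | methyl (6R,8E)-6-(tert-butyldimethylsilyloxy)-8-methylundeca-8,10-dien-2-ynoate | COC(=O)C#CCC[C@@H](O[Si](C)(C)C(C)(C)C)C/C(C)=C/C=C
F2 | step 8 | methyl 8α-(tert-butyldimethylsilyloxy)-11,12,13-trinoreudesma-1,4-dien-15-oate | COC(=O)C1=C2CC[C@@H](O[Si](C)(C)C(C)(C)C)C[C@@]2(C)C=CC1
F3 | step 8 | 8α-(tert-butyldimethylsilyloxy)-11,12,13-trinoreudesma-1,4-dien-15-ol | OCC1=C2CC[C@@H](O[Si](C)(C)C(C)(C)C)C[C@@]2(C)C=CC1
F4 | step 14 | 3-hydroxy-13-noreudesma-1,4-dien-8β,12-olide (C3 epimers) | O=C1C[C@H]2CC3=C(C)C(O)C=C[C@]3(C)C[C@H]2O1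
F5 | step 20 | potassium 13-(dimethylamino)-8β-hydroxy-3β-(tert-butyldimethylsilyloxy)eudesm-4-en-12-oate | CN(C)CC(C(=O)[O-])[C@H]1CC2=C(C)[C@@H](O[Si](C)(C)C(C)(C)C)CC[C@]2(C)C[C@H]1O.[K+]
F6 | step 20 | methyl 8β-hydroxy-3β-(tert-butyldimethylsilyloxy)-13-(trimethylammonio)eudesm-4-en-12-oate iodide | C[N+](C)(C)CC(C(=O)OC)[C@H]1CC2=C(C)[C@@H](O[Si](C)(C)C(C)(C)C)CC[C@]2(C)C[C@H]1O.[I-]
F7 | step 20 | methyl 8β-acetoxy-3β-(tert-butyldimethylsilyloxy)-13-(trimethylammonio)eudesm-4-en-12-oate iodide | C[N+](C)(C)CC(C(=O)OC)[C@H]1CC2=C(C)[C@@H](O[Si](C)(C)C(C)(C)C)CC[C@]2(C)C[C@H]1OC(C)=O.[I-]
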